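**Plan**
- Retrosynthetic cuts: the acetates and the acid go back to a diol ester; the C7–O bond to allylic oxidation of the C8=C17 methylene; C17 to methylenation of a C8 ketone; C11–C12 to a Julia–Kocienski olefination (side chain C12–C16 from (R)-2-methylsuccinic acid 4-methyl ester); then C5–C10 and C8–C9 are cut together.
- Enabling feature: in ring B the ring-fusion bond C5–C10 and the bond C8–C9 lie opposite each other, and the C10 methyl (C20) is cis to the C9 carbon substituent (C11). An (E)-C9=C10 enal adding to a C5–C8 diene held by the C1–C4 tether leaves exactly this pattern, so rings A and B can close in one step from an open chain.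
- Forward chain assembly: geranyl acetate gives C1, C2, C9–C11 and C20; reverse prenylation joins C3–C4 (gem-dimethyl, C3 carbinol); hydroboration, oxidation and a Wittig reaction add C7 and C8; γ-silylation forms the 1-silyloxydiene, and the enal is unveiled last.
- After the cycloaddition: side chain, hydrogenation, C8 ketone, C17 methylene, C7 hydroxylation, deprotection, diacetylation.
- Stereochemistry: C3 from the α-pinene-derived allylborane; C5, C9 and C10 from the cycloaddition (relative by alkene geometry and endo mode, absolute through C3); C13 from the chiral pool; C7 from axial oxygen delivery in the SeO2 oxidation.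

Key step: step 10

Remark on numbering: labdane numbering is used throughout (C1–C10 decalin, C11–C16 side chain with C16 the methyl on C13, C17 on C8, C20 on C10); the parent has 5α-H, 9α-H and 10β-CH3.
Assumption: 1, 4, 12 and 18 are taken as commercial; the C11=C12 alkene of 22 is drawn E, the usual outcome of this olefination, and its geometry is erased in step 15.

Step 1
Reactants: 1 geranyl acetate
Product: 3 (2E)-3-methyl-6-oxohex-2-en-1-yl acetate, via ozonide 2 (not isolated)
Conditions: O3 (about 1 equiv, Sudan Red 7B end point), CH2Cl2, −78 °C; then Me2S, −78 °C → rt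
Reagents that add atoms: ozone, [O-][O+]=O
Why: Ozonolysis should cleave the electron-rich 6,7-alkene much faster than the 2,3-alkene, which is deactivated by the allylic acetate, and Me2S reduces the ozonide to the aldehyde.

Step 2
Reactants: 3 (2E)-3-methyl-6-oxohex-2-en-1-yl acetate; 4 3-methylbuta-1,2-diene
Product: 7 (2E,6S)-6-hydroxy-3,7,7-trimethylnona-2,8-dien-1-yl acetate, via prenylborane 5 (not isolated), via borinate 6 (not isolated)
Conditions: (Ipc)2BH [from (−)-α-pinene], 4, THF, −25 °C; then 3, −78 °C; then 3 M aq NaOAc, 30% H2O2, 0 °C → rt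
Reagents that add atoms: diisopinocampheylborane, B([C@H]1C[C@H]2C[C@@H]([C@@H]1C)C2(C)C)[C@H]1C[C@H]2C[C@@H]([C@@H]1C)C2(C)C (boron and isopinocampheyl groups in intermediates 5 and 6 only)
Why: Brown asymmetric allylboration (reverse prenylation): hydroboration of the allene gives the γ,γ-dimethylallylborane, which should add through a chair six-membered transition state with allylic transposition, creating the quaternary C4 and, by re-face attack dictated by the isopinocampheyl groups, the (S)-carbinol at C3.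

Step 3
Reactants: 7 (2E,6S)-6-hydroxy-3,7,7-trimethylnona-2,8-dien-1-yl acetate
Product: 8 (2E,6S)-6-(tert-butyldimethylsilyloxy)-3,7,7-trimethylnona-2,8-dien-1-yl acetate
Conditions: TBSOTf, 2,6-lutidine, CH2Cl2, −78 → 0 °C
Reagents that add atoms: tert-butyldimethylsilyl trifluoromethanesulfonate, CC(C)(C)[Si](C)(C)OS(=O)(=O)C(F)(F)F
Why: Silylation with a silyl triflate is the standard way to protect a secondary alcohol flanked by a quaternary carbon, and the acetate is inert.

Step 4
Reactants: 8 (2E,6S)-6-(tert-butyldimethylsilyloxy)-3,7,7-trimethylnona-2,8-dien-1-yl acetate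
Product: 10 (2E,6S)-6-(tert-butyldimethylsilyloxy)-9-hydroxy-3,7,7-trimethylnon-2-en-1-yl acetate, via alkylborane 9 (not isolated)
Conditions: 9-BBN, THF, 0 °C → rt; then 3 M aq NaOAc, 30% H2O2, 0 °C → rt
Reagents that add atoms: 9-borabicyclo[3.3.1]nonane, B1C2CCCC1CCC2 (boron in intermediate 9 only); hydrogen peroxide, OO
Why: Anti-Markovnikov hydroboration–oxidation: 9-BBN should add only to the monosubstituted alkene (boron on the terminal carbon), leaving the trisubstituted alkene and the acetate, and the buffered peroxide oxidation keeps the acetate.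

Step 5
Reactants: 10 (2E,6S)-6-(tert-butyldimethylsilyloxy)-9-hydroxy-3,7,7-trimethylnon-2-en-1-yl acetate
Product: 11 (2E,6S)-6-(tert-butyldimethylsilyloxy)-3,7,7-trimethyl-9-oxonon-2-en-1-yl acetate
Conditions: Dess–Martin periodinane, NaHCO3, CH2Cl2, 0 °C → rt
Reagents that add atoms: none
Why: Dess–Martin oxidation of the primary alcohol under buffered conditions gives the aldehyde without touching the acetate or the silyl ether.

Step 6
Reactants: 11 (2E,6S)-6-(tert-butyldimethylsilyloxy)-3,7,7-trimethyl-9-oxonon-2-en-1-yl acetate; 12 (triphenylphosphoranylidene)acetaldehyde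
Product: 13 (2E,6S,9E)-6-(tert-butyldimethylsilyloxy)-3,7,7-trimethyl-11-oxoundeca-2,9-dien-1-yl acetate
Conditions: PhMe, 80 °C
Reagents that add atoms: none
Why: Wittig olefination with the stabilised formyl ylide adds C7 and C8 and should give the (E)-enal.

Step 7
Reactants: 13 (2E,6S,9E)-6-(tert-butyldimethylsilyloxy)-3,7,7-trimethyl-11-oxoundeca-2,9-dien-1-yl acetate
Product: 14 (2E,6S,8E,10E)-6-(tert-butyldimethylsilyloxy)-3,7,7-trimethyl-11-(triethylsilyloxy)undeca-2,8,10-trien-1-yl acetate
Conditions: Et3SiOTf, Et3N, Et2O, 0 °C → rt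
Reagents that add atoms: triethylsilyl trifluoromethanesulfonate, CC[Si](CC)(CC)OS(=O)(=O)C(F)(F)F
Why: Soft enolisation (O-silylation of the enal, then γ-deprotonation at C5) forms the silyl dienol ether; the s-trans enal should give the 1E enol ether, the tert-alkyl group at C4 should force the new C5=C6 bond to be E, and the acetate is not enolised under these conditions.

Step 8
Reactants: 14 (2E,6S,8E,10E)-6-(tert-butyldimethylsilyloxy)-3,7,7-trimethyl-11-(triethylsilyloxy)undeca-2,8,10-trien-1-yl acetate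
Product: 15 (2E,6S,8E,10E)-6-(tert-butyldimethylsilyloxy)-3,7,7-trimethyl-11-(triethylsilyloxy)undeca-2,8,10-trien-1-ol
Conditions: i-Bu2AlH, CH2Cl2, −78 °C; aq KNaC4H4O6 (potassium sodium tartrate) work-up
Reagents that add atoms: none
Why: Reductive cleavage of the acetate by the aluminium hydride at low temperature leaves silyl ethers and the silyl dienol ether untouched, and the near-neutral tartrate work-up avoids hydrolysis of the dienol ether.

Step 9
Reactants: 15 (2E,6S,8E,10E)-6-(tert-butyldimethylsilyloxy)-3,7,7-trimethyl-11-(triethylsilyloxy)undeca-2,8,10-trien-1-ol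
Product: 16 (2E,6S,8E,10E)-6-(tert-butyldimethylsilyloxy)-3,7,7-trimethyl-11-(triethylsilyloxy)undeca-2,8,10-trienal
Conditions: MnO2 (activated, excess), CH2Cl2, rt
Reagents that add atoms: none
Why: MnO2 oxidises only the allylic alcohol, under neutral heterogeneous conditions that should keep the silyl dienol ether and the E geometry of the C9=C10 bond, so the enal appears only after the diene is in place.

Step 10
Reactants: 16 (2E,6S,8E,10E)-6-(tert-butyldimethylsilyloxy)-3,7,7-trimethyl-11-(triethylsilyloxy)undeca-2,8,10-trienal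
Product: 17 (1R,2S,4aR,6S,8aS)-6-(tert-butyldimethylsilyloxy)-5,5,8a-trimethyl-2-(triethylsilyloxy)-1,2,4a,5,6,7,8,8a-octahydronaphthalene-1-carbaldehyde
Conditions: PhMe (0.01 M), BHT (cat.), Et3N (cat.), 150 °C, sealed tube
Reagents that add atoms: none
Why: Intramolecular Diels–Alder reaction, a concerted but asynchronous suprafacial [4+2] cycloaddition in which the electron-rich 1-silyloxydiene (C5=C6–C7=C8) adds to the enal (C9=C10), C5 bonding to the β-carbon C10 ahead of C8 bonding to C9. The closest known reaction type is the thermal cyclisation of (E)-terminally activated 1,7,9-decatrienes to trans-fused octalins, which has also been used to build drimane cores with an angular quaternary carbon beside a gem-dimethyl carbon. Ring B closes as the cyclohexene of the cycloadduct, and ring A closes in the same event as the four-carbon tether C1–C4 folds into a chair while C5–C10 forms. The E enal fixes the C9 formyl group cis to the C10 methyl group, the E,E diene fixes H5 cis to H8, the formyl-endo and tether-exo transition state sets C5 against C10 (trans fusion), and the C3 silyloxy group, equatorial on the chair tether, decides which diene face is attacked and hence the absolute configuration. The step needs endo and facial selectivity: the first should come from the E terminal formyl group and the early C5–C10 bond, helped by the C4 gem-dimethyl group that favours the folded chair, the second from C3; the configuration at C8 does not matter because C8 becomes a ketone in step 17.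

Step 11
Reactants: 18 (2R)-4-methoxy-2-methyl-4-oxobutanoic acid
Product: 19 methyl (3R)-4-hydroxy-3-methylbutanoate
Conditions: BH3·SMe2, THF, −10 °C → rt; MeOH quench
Reagents that add atoms: none
Why: Borane reduces the carboxylic acid chemoselectively (through the acyloxyborane) in the presence of the methyl ester, and the stereocentre is not involved.

Step 12
Reactants: 19 methyl (3R)-4-hydroxy-3-methylbutanoate
Product: 20 methyl (3R)-3-methyl-4-[(1-phenyl-1H-tetrazol-5-yl)sulfanyl]butanoate
Conditions: 1-phenyl-1H-tetrazole-5-thiol, PPh3, DIAD, THF, 0 °C → rt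
Reagents that add atoms: 1-phenyl-1H-tetrazole-5-thiol, Sc1nnnn1-c1ccccc1
Why: Mitsunobu thioetherification of the primary alcohol with the acidic heteroaryl thiol, run directly on the crude hydroxy ester to forestall lactonisation.

Step 13
Reactants: 20 methyl (3R)-3-methyl-4-[(1-phenyl-1H-tetrazol-5-yl)sulfanyl]butanoate
Product: 21 methyl (3R)-3-methyl-4-[(1-phenyl-1H-tetrazol-5-yl)sulfonyl]butanoate
Conditions: (NH4)6Mo7O24·4H2O (cat.), 30% H2O2, EtOH, 0 °C → rt
Reagents that add atoms: hydrogen peroxide, OO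
Why: Molybdate-catalysed peroxide oxidation of the sulfide to the sulfone is standard for these olefination reagents and tolerates the ester.

Step 14
Reactants: 17 (1R,2S,4aR,6S,8aS)-6-(tert-butyldimethylsilyloxy)-5,5,8a-trimethyl-2-(triethylsilyloxy)-1,2,4a,5,6,7,8,8a-octahydronaphthalene-1-carbaldehyde; 21 methyl (3R)-3-methyl-4-[(1-phenyl-1H-tetrazol-5-yl)sulfonyl]butanoate
Product: 22 methyl (11E,13R)-3β-(tert-butyldimethylsilyloxy)-8β-(triethylsilyloxy)-17-norlabda-6,11-dien-15-oate
Conditions: 21, KN(SiMe3)2, THF, −78 °C; then 17, −78 °C → rt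
Reagents that add atoms: none
Why: Julia–Kocienski olefination (carbanion addition, Smiles rearrangement, loss of SO2 and the tetrazololate) forms C11=C12; C13 is not acidic and is retained, and the low temperature should suppress enolisation at C9 and β-elimination of the C8 silyloxy group.

Step 15
Reactants: 22 methyl (11E,13R)-3β-(tert-butyldimethylsilyloxy)-8β-(triethylsilyloxy)-17-norlabda-6,11-dien-15-oate
Product: 23 methyl (13S)-3β-(tert-butyldimethylsilyloxy)-8β-(triethylsilyloxy)-17-norlabdan-15-oate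
Conditions: H2 (1 atm), PtO2 (cat.), EtOAc, rt
Reagents that add atoms: none
Why: Heterogeneous catalytic hydrogenation saturates both disubstituted alkenes without creating a stereocentre; platinum is chosen because it causes little double-bond migration toward C13 and little allylic C–O hydrogenolysis.

Step 16
Reactants: 23 methyl (13S)-3β-(tert-butyldimethylsilyloxy)-8β-(triethylsilyloxy)-17-norlabdan-15-oate
Product: 24 methyl (13S)-3β-(tert-butyldimethylsilyloxy)-8β-hydroxy-17-norlabdan-15-oate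
Conditions: AcOH–THF–H2O (3:1:1), 40 °C
Reagents that add atoms: none
Why: Selective acid-catalysed solvolysis of the triethylsilyl ether; the tert-butyldimethylsilyl ether beside the gem-dimethyl carbon should be far slower to cleave.

Step 17
Reactants: 24 methyl (13S)-3β-(tert-butyldimethylsilyloxy)-8β-hydroxy-17-norlabdan-15-oate
Product: 25 methyl (13S)-3β-(tert-butyldimethylsilyloxy)-8-oxo-17-norlabdan-15-oate
Conditions: Dess–Martin periodinane, NaHCO3, CH2Cl2, rt
Reagents that add atoms: none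
Why: Dess–Martin oxidation of the hindered axial alcohol gives the ketone, and C9 keeps its configuration because the equatorial side chain is the thermodynamically preferred epimer.

Step 18
Reactants: 25 methyl (13S)-3β-(tert-butyldimethylsilyloxy)-8-oxo-17-norlabdan-15-oate
Product: 26 methyl (13S)-3β-(tert-butyldimethylsilyloxy)labd-8(17)-en-15-oate
Conditions: Ph3PCH3Br, KOt-Bu, THF, 0 °C → reflux
Reagents that add atoms: methyltriphenylphosphonium bromide, C[P+](c1ccccc1)(c1ccccc1)c1ccccc1.[Br-]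
Why: Wittig methylenation installs C17; the unstabilised ylide should react with the ketone much faster than with the methyl ester.

Step 19
Reactants: 26 methyl (13S)-3β-(tert-butyldimethylsilyloxy)labd-8(17)-en-15-oate
Product: 27 methyl (13S)-3β-(tert-butyldimethylsilyloxy)-7α-hydroxylabd-8(17)-en-15-oate
Conditions: SeO2 (cat.), t-BuOOH, CH2Cl2, 0 °C → rt
Reagents that add atoms: tert-butyl hydroperoxide, CC(C)(C)OO (oxygen relayed through SeO2, O=[Se]=O)
Why: SeO2 allylic oxidation (ene reaction, then [2,3]-sigmatropic shift of the allylseleninic acid) should attack the C7 methylene rather than the hindered C9 methine and deliver oxygen axially on the α face, anti to the C10 methyl, to set the 7α-hydroxyl.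

Step 20
Reactants: 27 methyl (13S)-3β-(tert-butyldimethylsilyloxy)-7α-hydroxylabd-8(17)-en-15-oate
Product: 29 (13S)-3β,7α-dihydroxylabd-8(17)-en-15-oic acid, via diol ester 28 (not isolated)
Conditions: Bu4NF, THF, 60 °C; then LiOH, MeOH–H2O, rt; 1 M HCl work-up
Reagents that add atoms: lithium hydroxide, [Li+].[OH-]
Why: Fluoride-mediated cleavage of the hindered silyl ether followed by saponification of the methyl ester in the same flask; both conditions leave the allylic alcohol and the exocyclic alkene alone.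

Step 21
Reactants: 29 (13S)-3β,7α-dihydroxylabd-8(17)-en-15-oic acid
Product: 31 (13S)-3β,7α-diacetoxylabd-8(17)-en-15-oic acid, via mixed anhydride 30 (not isolated)
Conditions: Ac2O, pyridine, DMAP (cat.), rt; then aq NaHCO3–THF, rt; acidify to pH 3
Reagents that add atoms: acetic anhydride, CC(=O)OC(C)=O
Why: DMAP-catalysed acetylation esterifies both secondary alcohols; the carboxyl group is acetylated to a mixed anhydride that is hydrolysed selectively during the aqueous bicarbonate work-up.

**Compound list**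
1 | geranyl acetate, (2E)-3,7-dimethylocta-2,6-dien-1-yl acetate | CC(C)=CCC/C(C)=C/COC(C)=O | starting material
2 | ozonide, (2E)-5-(5,5-dimethyl-1,2,4-trioxolan-3-yl)-3-methylpent-2-en-1-yl acetate (both epimers at the trioxolane carbon) | CC1(C)OOC(CC/C(C)=C/COC(C)=O)O1 | intermediate
3 | (2E)-3-methyl-6-oxohex-2-en-1-yl acetate | O=CCC/C(C)=C/COC(C)=O | intermediate
4 | 3-methylbuta-1,2-diene | CC(C)=C=C | starting material
5 | prenylborane, B-(3-methylbut-2-en-1-yl)diisopinocampheylborane from (−)-α-pinene | CC(C)=CCB([C@H]1C[C@H]2C[C@@H]([C@@H]1C)C2(C)C)[C@H]1C[C@H]2C[C@@H]([C@@H]1C)C2(C)C | intermediate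
6 | borinate, (2E,6S)-6-[(diisopinocampheylboryl)oxy]-3,7,7-trimethylnona-2,8-dien-1-yl acetate | C=CC(C)(C)[C@H](CC/C(C)=C/COC(C)=O)OB([C@H]1C[C@H]2C[C@@H]([C@@H]1C)C2(C)C)[C@H]1C[C@H]2C[C@@H]([C@@H]1C)C2(C)C | intermediate
7 | (2E,6S)-6-hydroxy-3,7,7-trimethylnona-2,8-dien-1-yl acetate | C=CC(C)(C)[C@@H](O)CC/C(C)=C/COC(C)=O | intermediate
8 | (2E,6S)-6-(tert-butyldimethylsilyloxy)-3,7,7-trimethylnona-2,8-dien-1-yl acetate | C=CC(C)(C)[C@@H](O[Si](C)(C)C(C)(C)C)CC/C(C)=C/COC(C)=O | intermediate
9 | alkylborane, B-alkyl-9-borabicyclo[3.3.1]nonane from 8 (boron on the former terminal alkene carbon) | B1(CCC(C)(C)[C@@H](O[Si](C)(C)C(C)(C)C)CC/C(C)=C/COC(C)=O)C2CCCC1CCC2 | intermediate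
10 | (2E,6S)-6-(tert-butyldimethylsilyloxy)-9-hydroxy-3,7,7-trimethylnon-2-en-1-yl acetate | OCCC(C)(C)[C@@H](O[Si](C)(C)C(C)(C)C)CC/C(C)=C/COC(C)=O | intermediate
11 | (2E,6S)-6-(tert-butyldimethylsilyloxy)-3,7,7-trimethyl-9-oxonon-2-en-1-yl acetate | O=CCC(C)(C)[C@@H](O[Si](C)(C)C(C)(C)C)CC/C(C)=C/COC(C)=O | intermediate
12 | (triphenylphosphoranylidene)acetaldehyde | O=CC=P(c1ccccc1)(c1ccccc1)c1ccccc1 | starting material
13 | (2E,6S,9E)-6-(tert-butyldimethylsilyloxy)-3,7,7-trimethyl-11-oxoundeca-2,9-dien-1-yl acetate | O=C/C=C/CC(C)(C)[C@@H](O[Si](C)(C)C(C)(C)C)CC/C(C)=C/COC(C)=O | intermediate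
14 | (2E,6S,8E,10E)-6-(tert-butyldimethylsilyloxy)-3,7,7-trimethyl-11-(triethylsilyloxy)undeca-2,8,10-trien-1-yl acetate | CC[Si](CC)(CC)O/C=C/C=C/C(C)(C)[C@@H](O[Si](C)(C)C(C)(C)C)CC/C(C)=C/COC(C)=O | intermediate
15 | (2E,6S,8E,10E)-6-(tert-butyldimethylsilyloxy)-3,7,7-trimethyl-11-(triethylsilyloxy)undeca-2,8,10-trien-1-ol | CC[Si](CC)(CC)O/C=C/C=C/C(C)(C)[C@@H](O[Si](C)(C)C(C)(C)C)CC/C(C)=C/CO | intermediate
16 | (2E,6S,8E,10E)-6-(tert-butyldimethylsilyloxy)-3,7,7-trimethyl-11-(triethylsilyloxy)undeca-2,8,10-trienal | O=C/C=C(\C)CC[C@H](O[Si](C)(C)C(C)(C)C)C(C)(C)/C=C/C=C/O[Si](CC)(CC)CC | intermediate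
17 | (1R,2S,4aR,6S,8aS)-6-(tert-butyldimethylsilyloxy)-5,5,8a-trimethyl-2-(triethylsilyloxy)-1,2,4a,5,6,7,8,8a-octahydronaphthalene-1-carbaldehyde (trans-fused; 3β-OTBS, 8β-OTES, 9β-CHO, alkene C6=C7) | CC[Si](CC)(CC)O[C@H]1C=C[C@H]2C(C)(C)[C@@H](O[Si](C)(C)C(C)(C)C)CC[C@]2(C)[C@H]1C=O | intermediate
18 | (2R)-4-methoxy-2-methyl-4-oxobutanoic acid, (R)-2-methylsuccinic acid 4-methyl ester | COC(=O)C[C@@H](C)C(=O)O | starting material
19 | methyl (3R)-4-hydroxy-3-methylbutanoate | COC(=O)C[C@@H](C)CO | intermediate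
20 | methyl (3R)-3-methyl-4-[(1-phenyl-1H-tetrazol-5-yl)sulfanyl]butanoate | COC(=O)C[C@@H](C)CSc1nnnn1-c1ccccc1 | intermediate
21 | methyl (3R)-3-methyl-4-[(1-phenyl-1H-tetrazol-5-yl)sulfonyl]butanoate | COC(=O)C[C@@H](C)CS(=O)(=O)c1nnnn1-c1ccccc1 | intermediate
22 | methyl (11E,13R)-3β-(tert-butyldimethylsilyloxy)-8β-(triethylsilyloxy)-17-norlabda-6,11-dien-15-oate | CC[Si](CC)(CC)O[C@H]1C=C[C@H]2C(C)(C)[C@@H](O[Si](C)(C)C(C)(C)C)CC[C@]2(C)[C@H]1/C=C/[C@H](C)CC(=O)OC | intermediate
23 | methyl (13S)-3β-(tert-butyldimethylsilyloxy)-8β-(triethylsilyloxy)-17-norlabdan-15-oate | CC[Si](CC)(CC)O[C@H]1CC[C@H]2C(C)(C)[C@@H](O[Si](C)(C)C(C)(C)C)CC[C@]2(C)[C@H]1CC[C@H](C)CC(=O)OC | intermediate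
24 | methyl (13S)-3β-(tert-butyldimethylsilyloxy)-8β-hydroxy-17-norlabdan-15-oate | O[C@H]1CC[C@H]2C(C)(C)[C@@H](O[Si](C)(C)C(C)(C)C)CC[C@]2(C)[C@H]1CC[C@H](C)CC(=O)OC | intermediate
25 | methyl (13S)-3β-(tert-butyldimethylsilyloxy)-8-oxo-17-norlabdan-15-oate | O=C1CC[C@H]2C(C)(C)[C@@H](O[Si](C)(C)C(C)(C)C)CC[C@]2(C)[C@H]1CC[C@H](C)CC(=O)OC | intermediate
26 | methyl (13S)-3β-(tert-butyldimethylsilyloxy)labd-8(17)-en-15-oate | C=C1CC[C@H]2C(C)(C)[C@@H](O[Si](C)(C)C(C)(C)C)CC[C@]2(C)[C@H]1CC[C@H](C)CC(=O)OC | intermediate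
27 | methyl (13S)-3β-(tert-butyldimethylsilyloxy)-7α-hydroxylabd-8(17)-en-15-oate | C=C1[C@H](O)C[C@H]2C(C)(C)[C@@H](O[Si](C)(C)C(C)(C)C)CC[C@]2(C)[C@H]1CC[C@H](C)CC(=O)OC | intermediate
28 | diol ester, methyl (13S)-3β,7α-dihydroxylabd-8(17)-en-15-oate | C=C1[C@H](O)C[C@H]2C(C)(C)[C@@H](O)CC[C@]2(C)[C@H]1CC[C@H](C)CC(=O)OC | intermediate
29 | (13S)-3β,7α-dihydroxylabd-8(17)-en-15-oic acid | C=C1[C@H](O)C[C@H]2C(C)(C)[C@@H](O)CC[C@]2(C)[C@H]1CC[C@H](C)CC(=O)O | intermediate
30 | mixed anhydride, acetic (13S)-3β,7α-diacetoxylabd-8(17)-en-15-oic anhydride | C=C1[C@H](OC(C)=O)C[C@H]2C(C)(C)[C@@H](OC(C)=O)CC[C@]2(C)[C@H]1CC[C@H](C)CC(=O)OC(C)=O | intermediate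
31 | (13S)-3β,7α-diacetoxylabd-8(17)-en-15-oic acid, CNP0169875.1 (3S,5R,7R,9R,10S,13S) | C=C1[C@H](OC(C)=O)C[C@H]2C(C)(C)[C@@H](OC(C)=O)CC[C@]2(C)[C@H]1CC[C@H](C)CC(=O)O | target

Total step count: 21. Longest linear sequence: 18 steps (steps 1–10 and 14–21); steps 11–13 make sulfone 21.

**Steps most likely to fail**

1. Step 10. The cycloaddition may stall because the forming C5–C10 bond joins a carbon next to the gem-dimethyl carbon to a quaternary carbon, and prolonged heating may erode endo and facial selectivity or cleave the triethylsilyl dienol ether. The fallback replaces the uncatalysed thermal closure by Lewis-acid activation of the enal, which needs a diene that survives aluminium Lewis acids, namely a 1-acetoxydiene. It sets out from enal 13. Methanolysis of the acetate (K2CO3, MeOH, 0 °C) gives (2E,6S,9E)-6-(tert-butyldimethylsilyloxy)-11-hydroxy-5,5,9-trimethylundeca-2,9-dienal F1. Silylation of the primary hydroxyl (TBSCl, imidazole) gives (2E,6S,9E)-6,11-bis(tert-butyldimethylsilyloxy)-5,5,9-trimethylundeca-2,9-dienal F2. γ-Deprotonation with KOt-Bu at −78 °C and O-acetylation with AcCl should give (1E,3E,6S,9E)-6,11-bis(tert-butyldimethylsilyloxy)-5,5,9-trimethylundeca-1,3,9-trien-1-yl acetate F3. HF·pyridine buffered with pyridine removes only the primary allylic silyl ether to give (1E,3E,6S,9E)-6-(tert-butyldimethylsilyloxy)-11-hydroxy-5,5,9-trimethylundeca-1,3,9-trien-1-yl acetate F4, and MnO2 gives (1E,3E,6S,9E)-6-(tert-butyldimethylsilyloxy)-5,5,9-trimethyl-11-oxoundeca-1,3,9-trien-1-yl acetate F5. Me2AlCl (CH2Cl2, −78 → −20 °C) should then close both rings through the same endo transition state to 8β-acetoxy-3β-(tert-butyldimethylsilyloxy)-12,13,14,15,16,17-hexanorlabd-6-en-11-al F6. The conditions of step 14 (at −78 °C, to avoid β-elimination of acetate) give methyl (11E,13R)-8β-acetoxy-3β-(tert-butyldimethylsilyloxy)-17-norlabda-6,11-dien-15-oate F7, and those of step 15 give methyl (13S)-8β-acetoxy-3β-(tert-butyldimethylsilyloxy)-17-norlabdan-15-oate F8. Methanolysis of the secondary acetate (K2CO3, MeOH) comes back to the route at alcohol 24.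

2. Step 14. Addition of the bulky sulfonyl carbanion to the hindered aldehyde may be slow, leaving time for enolisation at C9 and β-elimination of the C8 silyloxy group. The fallback is a Wittig olefination with a smaller, unstabilised phosphorus ylide. It sets out from hydroxy ester 19 and aldehyde 17. Iodination of 19 (I2, PPh3, imidazole) gives methyl (3R)-4-iodo-3-methylbutanoate F9, and heating with PPh3 in MeCN gives [(2R)-4-methoxy-2-methyl-4-oxobutyl]triphenylphosphonium iodide F10. Deprotonation with NaN(SiMe3)2 (THF, −78 → 0 °C) and addition of 17 should give methyl (11Z,13R)-3β-(tert-butyldimethylsilyloxy)-8β-(triethylsilyloxy)-17-norlabda-6,11-dien-15-oate F11. Hydrogenation as in step 15 comes back to the route at 23.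

3. Step 19. The allylic oxidation may run on to the enone, attack the C9 methine, or deliver oxygen to the β face. The fallback introduces the C7 oxygen by enolate oxidation before the methylene group is made (Rubottom oxidation). It sets out from ketone 25. Kinetic enolisation toward the C7 methylene with LiN(i-Pr)2 and Me3SiCl in situ (THF, −78 °C) gives methyl (13S)-3β-(tert-butyldimethylsilyloxy)-8-(trimethylsilyloxy)-17-norlabd-7-en-15-oate F12. Epoxidation with m-CPBA (NaHCO3, CH2Cl2, 0 °C) from the α face, anti to the C10 methyl, and silyl migration should give methyl (13S)-3β-(tert-butyldimethylsilyloxy)-8-oxo-7α-(trimethylsilyloxy)-17-norlabdan-15-oate F13. Non-basic Takai–Lombardo methylenation (Zn, CH2Br2, TiCl4) gives methyl (13S)-3β-(tert-butyldimethylsilyloxy)-7α-(trimethylsilyloxy)labd-8(17)-en-15-oate F14, and K2CO3 in MeOH removes the trimethylsilyl group to come back to the route at 27.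

**Further compounds**
F1 | step 10 | (2E,6S,9E)-6-(tert-butyldimethylsilyloxy)-11-hydroxy-5,5,9-trimethylundeca-2,9-dienal | O=C/C=C/CC(C)(C)[C@@H](O[Si](C)(C)C(C)(C)C)CC/C(C)=C/CO
F2 | step 10 | (2E,6S,9E)-6,11-bis(tert-butyldimethylsilyloxy)-5,5,9-trimethylundeca-2,9-dienal | O=C/C=C/CC(C)(C)[C@@H](O[Si](C)(C)C(C)(C)C)CC/C(C)=C/CO[Si](C)(C)C(C)(C)C
F3 | step 10 | (1E,3E,6S,9E)-6,11-bis(tert-butyldimethylsilyloxy)-5,5,9-trimethylundeca-1,3,9-trien-1-yl acetate | CC(=O)O/C=C/C=C/C(C)(C)[C@@H](O[Si](C)(C)C(C)(C)C)CC/C(C)=C/CO[Si](C)(C)C(C)(C)C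
F4 | step 10 | (1E,3E,6S,9E)-6-(tert-butyldimethylsilyloxy)-11-hydroxy-5,5,9-trimethylundeca-1,3,9-trien-1-yl acetate | CC(=O)O/C=C/C=C/C(C)(C)[C@@H](O[Si](C)(C)C(C)(C)C)CC/C(C)=C/CO
F5 | step 10 | (1E,3E,6S,9E)-6-(tert-butyldimethylsilyloxy)-5,5,9-trimethyl-11-oxoundeca-1,3,9-trien-1-yl acetate | CC(=O)O/C=C/C=C/C(C)(C)[C@@H](O[Si](C)(C)C(C)(C)C)CC/C(C)=C/C=O
F6 | step 10 | 8β-acetoxy-3β-(tert-butyldimethylsilyloxy)-12,13,14,15,16,17-hexanorlabd-6-en-11-al | CC(=O)O[C@H]1C=C[C@H]2C(C)(C)[C@@H](O[Si](C)(C)C(C)(C)C)CC[C@]2(C)[C@H]1C=O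
F7 | step 10 | methyl (11E,13R)-8β-acetoxy-3β-(tert-butyldimethylsilyloxy)-17-norlabda-6,11-dien-15-oate | CC(=O)O[C@H]1C=C[C@H]2C(C)(C)[C@@H](O[Si](C)(C)C(C)(C)C)CC[C@]2(C)[C@H]1/C=C/[C@H](C)CC(=O)OC
F8 | step 10 | methyl (13S)-8β-acetoxy-3β-(tert-butyldimethylsilyloxy)-17-norlabdan-15-oate | CC(=O)O[C@H]1CC[C@H]2C(C)(C)[C@@H](O[Si](C)(C)C(C)(C)C)CC[C@]2(C)[C@H]1CC[C@H](C)CC(=O)OC
F9 | step 14 | methyl (3R)-4-iodo-3-methylbutanoate | COC(=O)C[C@@H](C)CI
F10 | step 14 | [(2R)-4-methoxy-2-methyl-4-oxobutyl]triphenylphosphonium iodide | COC(=O)C[C@@H](C)C[P+](c1ccccc1)(c1ccccc1)c1ccccc1.[I-]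
F11 | step 14 | methyl (11Z,13R)-3β-(tert-butyldimethylsilyloxy)-8β-(triethylsilyloxy)-17-norlabda-6,11-dien-15-oate | CC[Si](CC)(CC)O[C@H]1C=C[C@H]2C(C)(C)[C@@H](O[Si](C)(C)C(C)(C)C)CC[C@]2(C)[C@H]1/C=C\[C@H](C)CC(=O)OC
F12 | step 19 | methyl (13S)-3β-(tert-butyldimethylsilyloxy)-8-(trimethylsilyloxy)-17-norlabd-7-en-15-oate | C[Si](C)(C)OC1=CC[C@H]2C(C)(C)[C@@H](O[Si](C)(C)C(C)(C)C)CC[C@]2(C)[C@H]1CC[C@H](C)CC(=O)OC
F13 | step 19 | methyl (13S)-3β-(tert-butyldimethylsilyloxy)-8-oxo-7α-(trimethylsilyloxy)-17-norlabdan-15-oate | O=C1[C@H](O[Si](C)(C)C)C[C@H]2C(C)(C)[C@@H](O[Si](C)(C)C(C)(C)C)CC[C@]2(C)[C@H]1CC[C@H](C)CC(=O)OC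
F14 | step 19 | methyl (13S)-3β-(tert-butyldimethylsilyloxy)-7α-(trimethylsilyloxy)labd-8(17)-en-15-oate | C=C1[C@H](O[Si](C)(C)C)C[C@H]2C(C)(C)[C@@H](O[Si](C)(C)C(C)(C)C)CC[C@]2(C)[C@H]1CC[C@H](C)CC(=O)OC
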